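The vessel is closed and stirred. E is held at constant pressure and feeds dissolved G, and L meets G on two possible paths, one through Q to J and one without Q to Z.

| flask | L | E | Q | remark | time |
|---|---|---|---|---|---|
| green | 0.25 M | 200 mM (held) | 0.55 mM | run made earlier |  |
| red | 1 M | 200 mM (held) | 0.55 mM | run made earlier |  |
| ochre | 0.50 M | 200 mM (held) | 0.28 mM | run made earlier |  |
| maple | 0.50 M | 200 mM (held) | 0.55 mM |  | 5.0 h |
| elm | 0.50 M | 200 mM (held) | 0.55 mM |  | 6.0 h |

| run | time / h | J / % | L / % | Z / % |
|---|---|---|---|---|
| green | 0.200 | 0 | 99.6 | 0 |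
| green | 0.667 | 3.7 | 95.3 | 1.5 |
| green | 1.00 | 6.7 | 89.3 | 2.8 |
| green | 1.50 | 12.6 | 81.9 | 4.3 |
| green | 2.50 | 24.6 | 64.9 | 10.0 |
| green | 3.00 | 30.4 | 57.3 | 11.7 |
| red | 0.200 | 0 | 99.5 | 0 |
| red | 0.667 | 1.6 | 96.7 | 1.1 |
| red | 1.00 | 4.0 | 94.6 | 1.3 |
| red | 1.50 | 6.0 | 91.7 | 2.9 |
| red | 2.50 | 10.7 | 84.1 | 4.3 |
| red | 3.00 | 13.3 | 80.9 | 5.5 |
| ochre | 0.667 | 1.5 | 97.0 | 1.3 |
| ochre | 1.33 | 5.1 | 90.6 | 3.7 |
| ochre | 2.00 | 9.3 | 83.8 | 6.8 |
| ochre | 2.50 | 11.6 | 79.4 | 9.1 |
| ochre | 3.00 | 14.7 | 74.0 | 11.4 |

(standard deviation of a reading: 0.3 percentage points)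

1. which of these there is most of at the end, counted by the L in it, maple (L / J / Z)
2. which of these there is most of at the end, counted by the L in it, elm (L / J / Z)
3. how much there is at the end of the one of these that leads, in percent of the L charged: maple
4. how much there is at the end of the one of these that leads, in percent of the L charged: elm

- at the start none of G is dissolved
- the earlier runs were read with a standard deviation of 0.3 percentage points
- steps thought possible: E <-> G; L + G + Q -> Q + J; L + G -> Z

Each L that reacts takes one G, so I split the hours a turnover costs into two times. The refill time belongs to the gas reaching the liquid, and the use time belongs to L finding the G, so it should grow as L falls. I assume they add: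

saturation concentration / rate = refill time + use time

Between 1.50 h and 3.00 h, the red run loses L at 72.0 mM h⁻¹ around 0.863 M. Over the same span, the green run loses 41.0 mM h⁻¹ around 0.174 M. These two readings give, at maple's charge:

use time = 0.915 h

refill time = 2.25 h

Their ratio is 2.45. I call it the drag ratio, refill time over use time. In maple the refill is the longer time, which makes it the nearer thing to a rate-limiting step.

The forecast reads the same runs, “Rates show an induction period, then saturate with L”. It puts L ahead in maple at 47.5% and J ahead in elm at 44%. By my own reckoning, summing the two times along the fall of L, its maple figure costs 4.65 h. Red's start-up, read from its readings, adds 0.347 h, so I accept the forecast.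

The flasks give L at 48.2% in maple and J at 44.0% in elm.

    E ⇌ G, rate k1*(csat - [G]) (kL = 0.00630 min⁻¹)
    L + G + Q → Q + J (k = 88.0 M⁻² min⁻¹)
    L + G → Z (k = 0.0190 M⁻¹ min⁻¹)

L still leads in maple because of the drag of the transfer of E to G, as a part of the cause, together with the time given. With that drag taken away, maple holds 70.5% of J against 37.2%, and left ten times as long it holds 71.8%. One more flask like maple, charged with 0.12 M of L, takes my read-off drag ratio of 2.45 down to 0.589 at that charge, but the constants above give 1.28, so at its charge the refill is still the longer time. At 5.0 h that flask has J in the lead at 57.9%.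

(All runs were generated by integration on assumed constants.)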